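## Structural features

The target is a trans-fused hydroazulene (daucane skeleton): a cyclopentane (C1–C5) and a cycloheptanone (C1, C5–C10) share the C1–C5 bond, with the C1 methyl β and H-5 α. The five-membered ring carries the isopropyl carbinol C4 (hydroxyl β) next to C5. The seven-membered ring carries in unbroken sequence the 6α-(4-hydroxybenzoyloxy) carbon, the C7 ketone, the tertiary carbinol C8 (hydroxyl α, methyl β) and the secondary carbinol C9 (hydroxyl α), so C4/C5/C6 and C8/C9 are two runs of adjacent stereocentres, six in all with quaternary C1. Fragile elements are the β-hydroxy ketone C9–C8–C7 (retro-aldol, dehydration), the tertiary α-ketol at C8, the α-acyloxy ketone at C6 (epimerisation, acyl migration, ester cleavage), the acid-sensitive tertiary carbinol at C4 and the free phenol. The real difficulty is the seven-membered ring: five contiguous functionalised carbons (C5–C9) next to quaternary C1, with the cis-8,9-diol and the 6-ester on the α face and a trans ring fusion. A second difficulty is chemoselectivity between the C7 ketone and the C4 carbonyl that the isopropyl addition needs. The key step exploits that C7 is the centre of a three-carbon unit C6–C7–C8 whose ends are bonded to C5 and to the oxygen-bearing C9, and that C5 and C9 are 1,4-related through C1 and C10. The ring is therefore the union of a 1,4-keto aldehyde (C5, C1, C10, C9) and a 2-oxyallyl dianion equivalent (C6–C7–C8), and the C9 oxygen is the bridge oxygen of the annulation.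

## Logic of the disconnections

**Silyl groups and ester.** 31 is traced to 30 by returning three O–Si bonds, and 30 is cut at the C6 O–acyl bond into 28 and 29. The ester and the phenol are the most labile groups, so they come last; everything earlier then handles only silyl ethers. The forward steps must acylate a hindered secondary α-ketol without touching the tertiary C4 hydroxyl, and must desilylate without base.

**C6–O bond.** 28 is cut at C6–O to the silyl enol ether 27. C6 is oxidised only after C8 has become quaternary, so one enolisation direction exists. The forward step must deliver oxygen to the α face and leave the new hydroxyl free.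

**C4–isopropyl bond.** 27 is cut at the C4–C(isopropyl) bond to ketone 26, which goes back through alcohol 25 to benzyl ether 24. The carbinol is the one quaternary centre that a carbonyl addition can make, and the cut removes three carbons and a stereocentre. The demand is that C7 is not a free ketone at that moment (it is the enol ether) and that the C4 protecting group comes off without fluoride or acid.

**Enol ether and C5–H.** 24 goes back to ketone 23 (two O–Si bonds), and 23 to enone 22 (C5–H and C6–H, i.e. C5=C6 restored). The gain is an enone in which C6 cannot be enolised. The forward hydrogenation must add H to the α face of C5.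

**C8–O and C8–ester.** 22 is cut at C8–O to 20, and the C8–CO2Me bond is restored in 19. With C5=C6 present, the ketone can only enolise toward C8, so the hydroxylation is regiospecific. The ester is needed one step earlier as a blocking group. Demands: α-face hydroxylation at C8, and loss of the ester without loss of the C9 oxygen.

**C5–O bond.** 19 is closed from the C9 oxygen to C5 to give the oxygen-bridged 17. The enone and the 9α-oxygen are the two halves of a β-alkoxy ketone. The gain is a rigid oxabicycle in which C5 and C9 are defined. The forward elimination must go toward C6 only, which the quaternary C8 enforces.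

**C5–C6 and C8–C9 (key).** 17 is cut into keto aldehyde 12 and bis(silyloxy)diene 15. Two skeletal bonds, two rings and the C5/C9 configuration are removed at once, leaving a monocyclic ketone with one stereogenic quaternary carbon. The forward step must send the diene terminus to the ketone carbon and the ester-bearing carbon to the aldehyde carbon.

**C9=O and C4–O.** 12 goes back to alkene 10 (C9=O from C9=CH2), then to 9 (O–benzyl) and to 6 (C4–O). The aldehyde is kept masked as an allyl group until just before use. The oxidation at C4 must be regiospecific, which the quaternary C1 secures.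

**C1–C10 bond.** 6 is cut at the C1–allyl bond to enol carbonate 5, made from 2, which comes from 1 and 3. This reduces the only stereocentre that must be set by a catalyst to a racemic ketone. The forward step must be enantioselective at a fully substituted carbon, and the enol derivative must be the tetrasubstituted regioisomer.

**Diene.** 15 goes back by two O–Si bonds through 14 to 13. The demand is γ-deprotonation of the vinylogous ester in the second silylation.

## Other disconnections considered

**Alternative 1:** The cut removes C7–C8 and restores C5–C10, so the seven-membered ring is traced to a bicyclo[3.1.0]hexane, diazoketone A2, with a diazoacetyl group on C5 and an (E)-propenyl group on C10 on the same side of the cyclopropane. Forward, a Wolff rearrangement (silver-salt catalysis with sonication, or light) shifts C5 onto the diazo carbon C6. The ketene C6=C7 and the propenyl group then undergo a cis-divinylcyclopropane Cope rearrangement that forms C7–C8, breaks C5–C10 and gives dienone A1.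
- In its favour: one operation gives the complete hydroazulene with the C7 carbonyl, the C8 methyl, quaternary C1 and the C5=C6 enone, and the cyclopropane stereochemistry is transferred without external control.
- Against it here: A2 is a trisubstituted cyclopropane with a quaternary carbon, a ketal and a diazoketone, and should take clearly more steps than 12. The C1 methyl projects into the region where the two unsaturated arms must fold for the boat transition state. A1 has no oxygen on C9, so the 9α-hydroxyl would need regio- and face-selective functionalisation of the isolated C9=C10 bond next to quaternary C1. The C8 stereocentre made by the Cope step is erased when C8 is hydroxylated.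
- Comparison: on structure, A1 is the equal or the better of 17 in two respects: C8 already has its methyl with no ester to remove, and C4 arrives at the ketone oxidation level in protected form. 17 is the better in carrying the C9 oxygen with its configuration. On mechanism, both are cascades steered by ring geometry; the chosen one is intermolecular and convergent, the Wolff–Cope sequence is unimolecular and needs a hazardous diazo precursor. On step economy, the alternative should be longer before its key step and about equal after it.

**Alternative 2:** The cut is the C1–C5 bond of the five-membered ring, leading to the acyclic α-diazo-β-keto ester A4, which derives from (S)-citronellol A5; the methine carbon of A5 becomes C1. Forward, a dirhodium tetracarboxylate generates the carbenoid at C5, which inserts into the tertiary C1–H bond with retention and closes cyclopentanone A3, ester trans to the silyloxyethyl chain.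
- In its favour: the configuration of quaternary C1 comes from an inexpensive chiral-pool alcohol, and 1,5-insertion into a tertiary C–H bond is the preferred mode for such carbenoids. The C4 ketone exists before C7 does, so the isopropyl group could be added with no second ketone present. On this point the alternative is better than the chosen plan, which must mask C7 as an enol ether.
- Against it here: the key step makes only the five-membered ring and one C–C bond. The seven-membered ring with its four contiguous oxygenated carbons (C6–C9) must still be built from the ester carbon C6 and the chain C10–C9, with two more carbons, a medium-ring closure and separate control of C5, C6, C8 and C9.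
- Comparison: on structure, A3 holds C1, C4, C5 and C6 but none of the difficult ring, whereas 17 holds the whole bicyclic skeleton with C7 and C9 oxidised. On mechanism, the C–H insertion is the equal or the better in predictability, since retention is intrinsic; the annulation is the more enabling step. On step economy, the alternative is likely longer overall because ring construction is deferred.

**Alternative 3:** The cuts are C7–C8 and C1–C10, a (4+3) combination of vinylcyclopentene A7 (C1=C5–C6=C7) with the three-carbon vinylcarbenoid from vinyldiazoacetate A8 (C8–C9=C10). Forward, a chiral dirhodium tetracarboxylate converts A8 into a carbenoid that cyclopropanates the terminal C6=C7 bond of A7 at C8. The cis-divinylcyclopropane then rearranges (Cope) with formation of C1–C10 to give hexahydroazulene A6.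
- In its favour: the seven-membered ring and quaternary C1 are made in one catalytic, potentially enantioselective step from two simple fragments. This is better in convergence and in step count to the bicyclic core than the chosen plan, where C1 is set six steps before the annulation. The alkenes of A6 (C5=C6, C8=C9) sit where C6 and C8/C9 must later be oxygenated.
- Against it here: the Cope step must form a quaternary centre at a tetrasubstituted alkene carbon, and the C4 stereocentre may be mismatched with the catalyst. C7 emerges as a methylene that must be oxidised between two alkenes. C8 carries an ester that must be reduced all the way to methyl, not simply removed.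
- Comparison: on structure, A6 lacks the C7 and C9 oxygens that 17 has, but its C8=C9 alkene allows direct cis-dihydroxylation, the equal of the chosen sequence for the 8,9-diol. On mechanism, both are two-bond annulations relayed by a reactive intermediate (oxocarbenium ion versus cyclopropane); the chosen one is substrate-controlled, the alternative catalyst-controlled. On step economy, the alternative is shorter to its key intermediate but should lose that lead in the redox adjustments at C7 and C8.

Key step: step 9

**Remarks on the chemistry**
- Atom numbers C1–C10 are those of the target (C1 methyl-bearing fusion carbon, C4 isopropyl carbinol, C5 fusion CH, C6 acyloxy carbon, C7 ketone, C8 methyl carbinol, C9 CHOH, C10 CH2) and are used for all bicyclic intermediates; β is the face of the C1 methyl.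
- The structures of the key step were checked against the target: the quaternary carbon of 12 and 17 has the target configuration, and the oxygen bridge of 17 is trans to the C1 methyl at both C5 and C9, as a cis-fused oxocarbenium ion requires. No skeletal correction was needed.
- The C4 oxygen of 12 is carried as a benzyl ether, not a silyl ether. Later the C7 ketone must be masked as a silyl enol ether while C4 is unmasked and oxidised, which a silyl group on C4 would not allow.
- Assumption: the (R)-phosphinooxazoline ligand gives (R)-6, by analogy with six-membered enol carbonates; if the sense is opposite, the enantiomeric ligand is used.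
- The C4 epimer drawn (oxygen cis to the C1 methyl) is the one expected to predominate; the other epimer converges at 26. The C8 epimers of 17, 19 and 20 also converge.
- 4-(tert-Butyldimethylsilyloxy)benzoic acid 29 is taken as a purchased reagent.

## Route

Step 1
Reactants: 1 2-methylcyclopentanone
Product: 2 2-methyl-1-(trimethylsilyloxy)cyclopent-1-ene
Conditions: Me3SiCl, NaI, Et3N, MeCN, rt
Reagents that add atoms: chlorotrimethylsilane, C[Si](C)(C)Cl
Why: Silyl enol ether formation under equilibrating conditions (Me3SiI made in situ, amine base) should favour the tetrasubstituted enol ether; the minor regioisomer is removed by distillation or at the carbonate stage.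

Step 2
Reactants: 2 2-methyl-1-(trimethylsilyloxy)cyclopent-1-ene; 3 allyl chloroformate
Product: 5 allyl 2-methylcyclopent-1-en-1-yl carbonate, via lithium enolate 4 (not isolated)
Conditions: MeLi, THF, 0 °C; then 3, −78 °C → rt
Reagents that add atoms: none
Why: Si–O cleavage by MeLi gives the regiodefined lithium enolate without equilibration, and the chloroformate acylates it on oxygen to the allyl enol carbonate.

Step 3
Reactants: 5 allyl 2-methylcyclopent-1-en-1-yl carbonate
Product: 6 (R)-2-allyl-2-methylcyclopentan-1-one
Conditions: Pd2(dba)3 (2.5 mol %), (R)-t-BuPHOX [(R)-4-tert-butyl-2-(2-diphenylphosphinophenyl)-4,5-dihydrooxazole] (6.25 mol %), THF, 25 °C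
Reagents that add atoms: none
Why: Decarboxylative asymmetric allylic alkylation (Tsuji–Trost type): zerovalent palladium ionises the allyl carbonate, CO2 is lost, and the palladium enolate recombines with the allyl fragment inside the chiral ligand pocket, which selects the enolate face and sets quaternary C1. A ligand with electron-poor aryl groups on phosphorus is the usual remedy if the five-membered enolate is less selective.

Step 4
Reactants: 6 (R)-2-allyl-2-methylcyclopentan-1-one
Product: 9 (2R,5S)-2-allyl-5-hydroxy-2-methylcyclopentan-1-one (hydroxyl cis to methyl), via silyl enol ether 7 (not isolated), via silyloxy ketone 8 (not isolated)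
Conditions: LiN(i-Pr)2, Me3SiCl, THF, −78 °C; then mCPBA, CH2Cl2, 0 °C; then 1 M HCl, THF
Reagents that add atoms: 3-chloroperoxybenzoic acid, OOC(=O)c1cccc(Cl)c1
Why: Rubottom oxidation: the only enolisable position gives one silyl enol ether, its electron-rich double bond is epoxidised much faster than the monosubstituted allyl alkene, and silyl migration then acid hydrolysis gives the α-hydroxy ketone. Attack trans to the larger allyl group should favour the hydroxyl cis to methyl, but either C4 epimer serves.

Step 5
Reactants: 9 (2R,5S)-2-allyl-5-hydroxy-2-methylcyclopentan-1-one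
Product: 10 (2R,5S)-2-allyl-5-(benzyloxy)-2-methylcyclopentan-1-one
Conditions: benzyl 2,2,2-trichloroacetimidate, TfOH (cat.), CH2Cl2/cyclohexane, 0 °C → rt
Reagents that add atoms: benzyl 2,2,2-trichloroacetimidate, ClC(Cl)(Cl)C(=N)OCc1ccccc1
Why: Acid-catalysed O-benzylation with the imidate avoids base, under which α-hydroxy ketones enolise or rearrange. The benzyl ether survives silyl triflates, amide bases and homogeneous hydrogenation, and can later be removed without fluoride or acid.

Step 6
Reactants: 10 (2R,5S)-2-allyl-5-(benzyloxy)-2-methylcyclopentan-1-one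
Product: 12 (2R,5S)-5-(benzyloxy)-2-methyl-2-(2-oxoethyl)cyclopentan-1-one, via ozonide 11 (not isolated)
Conditions: O3, CH2Cl2, −78 °C (indicator end point); then PPh3, −78 °C → rt
Reagents that add atoms: ozone, [O-][O+]=O
Why: Ozonolysis with reductive work-up cleaves the terminal alkene to the aldehyde; the benzyl ether is spared if no excess ozone is used, and the 1,4-keto aldehyde is used promptly.

Step 7
Reactants: 13 methyl 2-methylacetoacetate
Product: 14 methyl (2Z)-2-methyl-3-(trimethylsilyloxy)but-2-enoate
Conditions: Me3SiCl, Et3N, hexane, rt
Reagents that add atoms: chlorotrimethylsilane, C[Si](C)(C)Cl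
Why: O-Silylation of the enolised β-keto ester gives the conjugated silyl enol ether; its geometry is of no consequence.

Step 8
Reactants: 14 methyl (2Z)-2-methyl-3-(trimethylsilyloxy)but-2-enoate
Product: 15 (1Z)-1-methoxy-2-methyl-1,3-bis(trimethylsilyloxy)buta-1,3-diene
Conditions: LiN(i-Pr)2, THF, −78 °C; then Me3SiCl, −78 → 0 °C
Reagents that add atoms: chlorotrimethylsilane, C[Si](C)(C)Cl
Why: γ-Deprotonation of the vinylogous ester gives the dienolate, which is silylated on the ester oxygen to the 1,3-bis(silyloxy)diene; it is distilled and used fresh.

Step 9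
Reactants: 12 (2R,5S)-5-(benzyloxy)-2-methyl-2-(2-oxoethyl)cyclopentan-1-one; 15 (1Z)-1-methoxy-2-methyl-1,3-bis(trimethylsilyloxy)buta-1,3-diene
Product: 17 methyl 4β-(benzyloxy)-5α,9α-epoxy-1β,8β-dimethyl-7-oxoperhydroazulene-8α-carboxylate (oxygen bridge C5–O–C9; 8-oxabicyclo[3.2.1]octan-3-one fused to the cyclopentane), via silyl lactol mono-adduct 16 (not isolated)
Conditions: Me3SiOTf (0.2–1.0 equiv), CH2Cl2, −78 → −20 °C
Reagents that add atoms: none
Why: Me3SiOTf silylates the aldehyde of 12, the ring-ketone oxygen adds to the activated C9, and the bicyclic oxocarbenium ion at C5 is captured by the unsubstituted terminus (C6) of 15 in a Mukaiyama-type addition to give 16; ionisation of the C9 silyloxy group then gives a second oxocarbenium ion, which the tethered silyl enol ether attacks through C8. The closest known reaction type is the silyl-triflate-promoted (3+4) annulation of 1,4-keto aldehydes with 1,3-bis(silyloxy)dienes through neighbouring-carbonyl participation. The first ring, the oxolane C5–O–C9–C10–C1, closes by 5-exo-trig attack of oxygen on the aldehyde; the second, the seven-membered carbocycle, closes by 7-exo-trig attack of the enol carbon C8 on the exocyclic C9=O+ bond, which also completes the six-membered oxanone of the 8-oxabicyclo[3.2.1]octane. C5 is controlled by C1: the bicyclic ion can accept the nucleophile only so that the two five-membered rings stay cis-fused, which puts C6 cis to the C1 methyl and the oxygen on the α face. C9 is controlled by the tether: the three-carbon bridge can span C5 and C9 only cis across the oxolane, so the C9–O bond is α as well. C8 is set in the chair-like closure and has no bearing on the target (drawn with the ester on the bridge side). The step needs regioselectivity (diene terminus to the ketone carbon, ester-bearing carbon to the aldehyde carbon), which rests on intramolecular ketone participation outrunning direct addition to the aldehyde and on the terminal carbon being the most nucleophilic site of 15; the hindered α-benzyloxy ketone is the weak point of this control.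

Step 10
Reactants: 17 methyl 4β-(benzyloxy)-5α,9α-epoxy-1β,8β-dimethyl-7-oxoperhydroazulene-8α-carboxylate
Product: 19 methyl 4β-(benzyloxy)-9α-(tert-butyldimethylsilyloxy)-1β,8β-dimethyl-7-oxohydroazul-5-ene-8α-carboxylate (C5=C6 enone), via bicyclic silyl enol ether 18 (not isolated)
Conditions: t-BuMe2SiOTf, Et3N, CH2Cl2, 0 °C → rt
Reagents that add atoms: tert-butyldimethylsilyl trifluoromethanesulfonate, CC(C)(C)[Si](C)(C)OS(=O)(=O)C(F)(F)F
Why: Soft enolisation can only go toward C6 because C8 is quaternary; silylation of the bridge oxygen then lets the enol ether expel C5–O (vinylogous β-elimination), giving the C5=C6 enone and leaving the oxygen on C9 as the 9α-silyl ether, so no free β-alkoxide that could undergo retro-aldol cleavage is formed.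

Step 11
Reactants: 19 methyl 4β-(benzyloxy)-9α-(tert-butyldimethylsilyloxy)-1β,8β-dimethyl-7-oxohydroazul-5-ene-8α-carboxylate
Product: 20 4β-(benzyloxy)-9α-(tert-butyldimethylsilyloxy)-1β,8β-dimethylhydroazul-5-en-7-one (8α-H)
Conditions: LiCl, H2O, DMSO, 140 °C
Reagents that add atoms: none
Why: Krapcho dealkoxycarbonylation: chloride demethylates the hindered ester by SN2 attack at methyl (no retro-Claisen on the non-enolisable β-keto ester), the carboxylate loses CO2, and water protonates the dienolate. The 9-silyloxy group lies near the plane of the cross-conjugated dienolate, which should disfavour its β-elimination; the C8 epimer ratio is irrelevant.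

Step 12
Reactants: 20 4β-(benzyloxy)-9α-(tert-butyldimethylsilyloxy)-1β,8β-dimethylhydroazul-5-en-7-one
Product: 22 4β-(benzyloxy)-9α-(tert-butyldimethylsilyloxy)-8α-hydroxy-1β,8β-dimethylhydroazul-5-en-7-one, via potassium dienolate 21 (not isolated)
Conditions: KN(SiMe3)2, THF, −78 °C; then 3-phenyl-2-(phenylsulfonyl)oxaziridine, −78 °C; aq NH4Cl
Reagents that add atoms: 3-phenyl-2-(phenylsulfonyl)oxaziridine, O=S(=O)(c1ccccc1)N1OC1c1ccccc1
Why: Kinetic α′-deprotonation of the enone is regiospecific for C8 (C6 is vinylic), and the cross-conjugated enolate is hydroxylated by the N-sulfonyloxaziridine (enolate oxidation). In the dienolate, C10 is the only out-of-plane ring atom and lies on the α face, so attack anti to the pseudoaxial C9–Hβ and away from the C1 methyl should place the new hydroxyl α, cis to the in-plane 9α-silyloxy group.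

Step 13
Reactants: 22 4β-(benzyloxy)-9α-(tert-butyldimethylsilyloxy)-8α-hydroxy-1β,8β-dimethylhydroazul-5-en-7-one
Product: 23 4β-(benzyloxy)-9α-(tert-butyldimethylsilyloxy)-8α-hydroxy-1β,8β-dimethyl-5αH-perhydroazulen-7-one (trans-fused)
Conditions: H2 (1 atm), [Ir(cod)(PCy3)(py)]PF6 (5 mol %), CH2Cl2, rt
Reagents that add atoms: none
Why: Hydroxyl-directed homogeneous hydrogenation: the homoallylic 8α-hydroxyl binds the cationic iridium catalyst and delivers H2 to the α face of C5=C6. That face is also the open one sterically (the C1 methyl on the carbon next to C5 blocks β), so H-5 becomes α and the ring fusion trans.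

Step 14
Reactants: 23 4β-(benzyloxy)-9α-(tert-butyldimethylsilyloxy)-8α-hydroxy-1β,8β-dimethyl-5αH-perhydroazulen-7-one
Product: 24 4β-(benzyloxy)-7,8α,9α-tris(tert-butyldimethylsilyloxy)-1β,8β-dimethyl-5αH-hydroazul-6-ene
Conditions: t-BuMe2SiOTf (excess), Et3N, CH2Cl2, 0 °C → rt
Reagents that add atoms: tert-butyldimethylsilyl trifluoromethanesulfonate, CC(C)(C)[Si](C)(C)OS(=O)(=O)C(F)(F)F
Why: The silyl triflate silylates the tertiary 8-hydroxyl and, by soft enolisation toward the only enolisable position C6, converts the C7 ketone into its silyl enol ether. This masks C7 against the organometallic reagent of step 17 and is also the substrate for the C6 oxidation of step 18.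

Step 15
Reactants: 24 4β-(benzyloxy)-7,8α,9α-tris(tert-butyldimethylsilyloxy)-1β,8β-dimethyl-5αH-hydroazul-6-ene
Product: 25 7,8α,9α-tris(tert-butyldimethylsilyloxy)-1β,8β-dimethyl-5αH-hydroazul-6-en-4β-ol
Conditions: H2 (1 atm), Pd/C, EtOAc, rt
Reagents that add atoms: none
Why: Neutral hydrogenolysis of the benzyl ether; the trisubstituted silyl enol ether, flanked by the quaternary C8 and the ring fusion, and the silyl ethers should survive.

Step 16
Reactants: 25 7,8α,9α-tris(tert-butyldimethylsilyloxy)-1β,8β-dimethyl-5αH-hydroazul-6-en-4β-ol
Product: 26 7,8α,9α-tris(tert-butyldimethylsilyloxy)-1β,8β-dimethyl-5αH-hydroazul-6-en-4-one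
Conditions: Dess–Martin periodinane, pyridine, CH2Cl2, 0 °C → rt
Reagents that add atoms: none
Why: Buffered periodinane oxidation of the secondary alcohol to the cyclopentanone under non-enolising conditions, so that C5 (α to the new ketone and allylic to the enol ether) is not disturbed.

Step 17
Reactants: 26 7,8α,9α-tris(tert-butyldimethylsilyloxy)-1β,8β-dimethyl-5αH-hydroazul-6-en-4-one
Product: 27 7,8α,9α-tris(tert-butyldimethylsilyloxy)-4α-isopropyl-1β,8β-dimethyl-5αH-hydroazul-6-en-4β-ol
Conditions: i-PrMgCl, CeCl3, THF, −78 → 0 °C; aq NH4Cl
Reagents that add atoms: isopropylmagnesium chloride, CC(C)[Mg]Cl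
Why: Organocerium 1,2-addition (low basicity, suppresses enolisation and β-hydride reduction) to the only free carbonyl. The nucleophile should approach C4 from the α face, anti to the 1,3-related axial C1 methyl, giving the 4β-hydroxyl and the 4α-isopropyl group.

Step 18
Reactants: 27 7,8α,9α-tris(tert-butyldimethylsilyloxy)-4α-isopropyl-1β,8β-dimethyl-5αH-hydroazul-6-en-4β-ol
Product: 28 8α,9α-bis(tert-butyldimethylsilyloxy)-4β,6α-dihydroxy-4α-isopropyl-1β,8β-dimethyl-5αH-perhydroazulen-7-one
Conditions: OsO4 (2 mol %), N-methylmorpholine N-oxide, acetone/H2O, 0 °C → rt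
Reagents that add atoms: N-methylmorpholine N-oxide (oxygen delivered through OsO4), C[N+]1([O-])CCOCC1
Why: Osmylation of the silyl enol ether, a Rubottom-type α-hydroxylation in which the osmate ester hydrolyses with loss of silanol so the new hydroxyl is free. OsO4 should add to the α face of C6=C7, anti to the axial C1 methyl that is 1,3 to C6; the 6α (equatorial) epimer is also the one favoured by equilibration through the enol.

Step 19
Reactants: 28 8α,9α-bis(tert-butyldimethylsilyloxy)-4β,6α-dihydroxy-4α-isopropyl-1β,8β-dimethyl-5αH-perhydroazulen-7-one; 29 4-(tert-butyldimethylsilyloxy)benzoic acid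
Product: 30 8α,9α-bis(tert-butyldimethylsilyloxy)-4β-hydroxy-4α-isopropyl-1β,8β-dimethyl-7-oxo-5αH-perhydroazulen-6α-yl 4-(tert-butyldimethylsilyloxy)benzoate
Conditions: DCC, DMAP, CH2Cl2, rt
Reagents that add atoms: none
Why: Steglich esterification acylates the secondary 6-hydroxyl; the tertiary 4-hydroxyl does not react under these conditions and the phenol is protected as its silyl ether.

Step 20
Reactants: 30 8α,9α-bis(tert-butyldimethylsilyloxy)-4β-hydroxy-4α-isopropyl-1β,8β-dimethyl-7-oxo-5αH-perhydroazulen-6α-yl 4-(tert-butyldimethylsilyloxy)benzoate
Product: 31 4β,8α,9α-trihydroxy-4α-isopropyl-1β,8β-dimethyl-7-oxo-5αH-perhydroazulen-6α-yl 4-hydroxybenzoate (CNP0241001.1)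
Conditions: HF·pyridine, pyridine, THF, 0 °C → rt
Reagents that add atoms: none
Why: Acidic fluoride removes the aryl, secondary and tertiary silyl ethers in one operation, avoiding the basic conditions that would cause retro-aldol cleavage, C6 epimerisation or acyl migration.

## Compound list

1 | 2-methylcyclopentanone | CC1CCCC1=O | starting material
2 | 2-methyl-1-(trimethylsilyloxy)cyclopent-1-ene | CC1=C(O[Si](C)(C)C)CCC1 | intermediate
3 | allyl chloroformate | C=CCOC(Cl)=O | starting material
4 | lithium 2-methylcyclopent-1-en-1-olate (not isolated) | CC1=C([O-])CCC1.[Li+] | intermediate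
5 | allyl 2-methylcyclopent-1-en-1-yl carbonate | C=CCOC(=O)OC1=C(C)CCC1 | intermediate
6 | (R)-2-allyl-2-methylcyclopentan-1-one | C=CC[C@@]1(C)CCCC1=O | intermediate
7 | (R)-(5-allyl-5-methylcyclopent-1-en-1-yloxy)trimethylsilane (not isolated) | C=CC[C@@]1(C)CCC=C1O[Si](C)(C)C | intermediate
8 | (2R,5S)-2-allyl-2-methyl-5-(trimethylsilyloxy)cyclopentan-1-one (not isolated) | C=CC[C@@]1(C)CC[C@H](O[Si](C)(C)C)C1=O | intermediate
9 | (2R,5S)-2-allyl-5-hydroxy-2-methylcyclopentan-1-one | C=CC[C@@]1(C)CC[C@H](O)C1=O | intermediate
10 | (2R,5S)-2-allyl-5-(benzyloxy)-2-methylcyclopentan-1-one | C=CC[C@@]1(C)CC[C@H](OCc2ccccc2)C1=O | intermediate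
11 | ozonide (1,2,4-trioxolane) of 10 (not isolated) | C1(OCOO1)C[C@@]2(C)CC[C@H](OCc3ccccc3)C2=O | intermediate
12 | (2R,5S)-5-(benzyloxy)-2-methyl-2-(2-oxoethyl)cyclopentan-1-one | O=CC[C@@]1(C)CC[C@H](OCc2ccccc2)C1=O | intermediate
13 | methyl 2-methylacetoacetate | COC(=O)C(C)C(C)=O | starting material
14 | methyl (2Z)-2-methyl-3-(trimethylsilyloxy)but-2-enoate | COC(=O)/C(C)=C(/C)O[Si](C)(C)C | intermediate
15 | (1Z)-1-methoxy-2-methyl-1,3-bis(trimethylsilyloxy)buta-1,3-diene | CO/C(O[Si](C)(C)C)=C(C)/C(=C)O[Si](C)(C)C | intermediate
16 | mono-adduct: cis-fused 2-(trimethylsilyloxy)oxolane bearing the silyl enol ether of the β-keto ester on C5 (not isolated) | COC(=O)C(C)=C(O[Si](C)(C)C)C[C@]23OC(O[Si](C)(C)C)C[C@@]2(C)CC[C@@H]3OCc4ccccc4 | intermediate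
17 | methyl 4β-(benzyloxy)-5α,9α-epoxy-1β,8β-dimethyl-7-oxoperhydroazulene-8α-carboxylate | COC(=O)[C@]1(C)C(=O)C[C@]23O[C@H]1C[C@@]2(C)CC[C@@H]3OCc4ccccc4 | intermediate
18 | C6=C7 tert-butyldimethylsilyl enol ether of 17 (not isolated) | COC(=O)[C@]1(C)C(O[Si](C)(C)C(C)(C)C)=C[C@]23O[C@H]1C[C@@]2(C)CC[C@@H]3OCc4ccccc4 | intermediate
19 | methyl 4β-(benzyloxy)-9α-(tert-butyldimethylsilyloxy)-1β,8β-dimethyl-7-oxohydroazul-5-ene-8α-carboxylate | c3ccccc3CO[C@H]1CC[C@]2(C)C[C@H](O[Si](C)(C)C(C)(C)C)[C@](C)(C(=O)OC)C(=O)C=C21 | intermediate
20 | 4β-(benzyloxy)-9α-(tert-butyldimethylsilyloxy)-1β,8β-dimethylhydroazul-5-en-7-one | c3ccccc3CO[C@H]1CC[C@]2(C)C[C@H](O[Si](C)(C)C(C)(C)C)[C@@H](C)C(=O)C=C21 | intermediate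
21 | potassium cross-conjugated dienolate of 20 (not isolated) | c3ccccc3CO[C@H]1CC[C@]2(C)C[C@H](O[Si](C)(C)C(C)(C)C)C(C)=C([O-])C=C21.[K+] | intermediate
22 | 4β-(benzyloxy)-9α-(tert-butyldimethylsilyloxy)-8α-hydroxy-1β,8β-dimethylhydroazul-5-en-7-one | c3ccccc3CO[C@H]1CC[C@]2(C)C[C@H](O[Si](C)(C)C(C)(C)C)[C@](C)(O)C(=O)C=C21 | intermediate
23 | 4β-(benzyloxy)-9α-(tert-butyldimethylsilyloxy)-8α-hydroxy-1β,8β-dimethyl-5αH-perhydroazulen-7-one | c3ccccc3CO[C@H]1CC[C@]2(C)C[C@H](O[Si](C)(C)C(C)(C)C)[C@](C)(O)C(=O)C[C@H]21 | intermediate
24 | 4β-(benzyloxy)-7,8α,9α-tris(tert-butyldimethylsilyloxy)-1β,8β-dimethyl-5αH-hydroazul-6-ene | c3ccccc3CO[C@H]1CC[C@]2(C)C[C@H](O[Si](C)(C)C(C)(C)C)[C@](C)(O[Si](C)(C)C(C)(C)C)C(O[Si](C)(C)C(C)(C)C)=C[C@H]21 | intermediate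
25 | 7,8α,9α-tris(tert-butyldimethylsilyloxy)-1β,8β-dimethyl-5αH-hydroazul-6-en-4β-ol | O[C@H]1CC[C@]2(C)C[C@H](O[Si](C)(C)C(C)(C)C)[C@](C)(O[Si](C)(C)C(C)(C)C)C(O[Si](C)(C)C(C)(C)C)=C[C@H]21 | intermediate
26 | 7,8α,9α-tris(tert-butyldimethylsilyloxy)-1β,8β-dimethyl-5αH-hydroazul-6-en-4-one | O=C1CC[C@]2(C)C[C@H](O[Si](C)(C)C(C)(C)C)[C@](C)(O[Si](C)(C)C(C)(C)C)C(O[Si](C)(C)C(C)(C)C)=C[C@H]21 | intermediate
27 | 7,8α,9α-tris(tert-butyldimethylsilyloxy)-4α-isopropyl-1β,8β-dimethyl-5αH-hydroazul-6-en-4β-ol | CC(C)[C@]1(O)CC[C@]2(C)C[C@H](O[Si](C)(C)C(C)(C)C)[C@](C)(O[Si](C)(C)C(C)(C)C)C(O[Si](C)(C)C(C)(C)C)=C[C@H]21 | intermediate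
28 | 8α,9α-bis(tert-butyldimethylsilyloxy)-4β,6α-dihydroxy-4α-isopropyl-1β,8β-dimethyl-5αH-perhydroazulen-7-one | CC(C)[C@]1(O)CC[C@]2(C)C[C@H](O[Si](C)(C)C(C)(C)C)[C@](C)(O[Si](C)(C)C(C)(C)C)C(=O)[C@H](O)[C@H]21 | intermediate
29 | 4-(tert-butyldimethylsilyloxy)benzoic acid | CC(C)(C)[Si](C)(C)Oc1ccc(cc1)C(=O)O | starting material
30 | 6-O-[4-(tert-butyldimethylsilyloxy)benzoyl] derivative of 28 | CC(C)[C@]1(O)CC[C@]2(C)C[C@H](O[Si](C)(C)C(C)(C)C)[C@](C)(O[Si](C)(C)C(C)(C)C)C(=O)[C@H](OC(=O)c3ccc(O[Si](C)(C)C(C)(C)C)cc3)[C@H]21 | intermediate
31 | 4β,8α,9α-trihydroxy-4α-isopropyl-1β,8β-dimethyl-7-oxo-5αH-perhydroazulen-6α-yl 4-hydroxybenzoate (CNP0241001.1) | CC(C)[C@]1(O)CC[C@]2(C)C[C@H](O)[C@](C)(O)C(=O)[C@H](OC(=O)c3ccc(O)cc3)[C@H]21 | target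

## Step count and least certain steps

Total: 20 steps. Longest linear sequence: 18 steps (steps 1–6 and 9–20); the diene branch is steps 7–8.

**Step 9 (key step).** The most likely failure is loss of regiocontrol by direct addition of the diene terminus to the free aldehyde. The ketone of 12 is flanked by a quaternary carbon and an alkoxy-bearing carbon, and its oxygen is a weaker participant than in simpler keto aldehydes. A second risk is stalling after the first bond, because the second closure joins a fully substituted nucleophilic carbon to C9. Fallback: starting from 12, equilibrating acetalisation (MeOH, HC(OMe)3, catalytic sulfonic acid) gives the cis-fused bicyclic bis-acetal 6-(benzyloxy)-2,6a-dimethoxy-3a-methylhexahydro-2H-cyclopenta[b]furan F1. F1 is then treated with 15 and Me3SiOTf. The tertiary ketal carbon C5 ionises first, so the diene terminus is delivered to C5 with no free aldehyde in competition, and the second ionisation at C9 closes the ring. The route is rejoined at 17.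

**Step 12.** The most likely failure is poor facial selectivity of the enolate oxidation, with the oxidant reaching C8 from the β face if the C9 silyloxy group hinders the α face more than expected. Partial γ-deprotonation at C4 is a lesser risk. Fallback: starting from 20, desilylation (HF·pyridine) gives the β-hydroxy enone 4β-(benzyloxy)-9α-hydroxy-1β,8β-dimethylhydroazul-5-en-7-one F2. Acid-catalysed dehydration (TsOH, benzene, reflux) gives the cross-conjugated dienone 4β-(benzyloxy)-1β,8-dimethylhydroazula-5,8-dien-7-one F3. OsO4/N-methylmorpholine N-oxide should dihydroxylate the less hindered C8=C9 bond from the α face, anti to the axial C1 methyl, to give the 8α,9α-diol F4. Selective silylation of the secondary hydroxyl (t-BuMe2SiCl, imidazole) returns the route to 22. This fallback gives up the C9 configuration from the key step and re-creates it by syn-dihydroxylation.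

**Step 15.** The most likely failure is saturation or cleavage of the silyl enol ether competing with hydrogenolysis of the hindered benzyl ether. Fallback: the order of protecting-group operations is changed. Starting from 23, hydrogenolysis (H2, Pd/C) before any enol ether exists gives the diol 9α-(tert-butyldimethylsilyloxy)-4β,8α-dihydroxy-1β,8β-dimethyl-5αH-perhydroazulen-7-one F5. Acetylation of the secondary hydroxyl (Ac2O, pyridine) gives the 4-acetate F6. The conditions of step 14 convert F6 into the acetate tris(silyl) enol ether F7. Reduction with i-Bu2AlH at −78 °C, which leaves silyl enol ethers intact, removes the acetate and returns the route to 25.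

**Step 17.** The most likely failure is deprotonation at C5 (α to the new ketone and allylic to the enol ether), with loss of the trans ring fusion or double-bond migration, or β-hydride reduction of the ketone by the secondary Grignard reagent. Fallback: starting from 26, the less basic, non-reducing CH2=C(CH3)MgBr with CeCl3 gives the isopropenyl carbinol 7,8α,9α-tris(tert-butyldimethylsilyloxy)-4α-isopropenyl-1β,8β-dimethyl-5αH-hydroazul-6-en-4β-ol F8. Hydrogenation of the 1,1-disubstituted alkene with H2 and RhCl(PPh3)3, which should spare the hindered enol ether, returns the route to 27.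

## Further compounds

F1 | step 9 | 6-(benzyloxy)-2,6a-dimethoxy-3a-methylhexahydro-2H-cyclopenta[b]furan (cis-fused; anomeric mixture at C9) | CO[C@]23OC(OC)C[C@@]2(C)CC[C@@H]3OCc4ccccc4
F2 | step 12 | 4β-(benzyloxy)-9α-hydroxy-1β,8β-dimethylhydroazul-5-en-7-one | c3ccccc3CO[C@H]1CC[C@]2(C)C[C@H](O)[C@@H](C)C(=O)C=C21
F3 | step 12 | 4β-(benzyloxy)-1β,8-dimethylhydroazula-5,8-dien-7-one | c3ccccc3CO[C@H]1CC[C@]2(C)CC=C(C)C(=O)C=C21
F4 | step 12 | 4β-(benzyloxy)-8α,9α-dihydroxy-1β,8β-dimethylhydroazul-5-en-7-one | c3ccccc3CO[C@H]1CC[C@]2(C)C[C@H](O)[C@](C)(O)C(=O)C=C21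
F5 | step 15 | 9α-(tert-butyldimethylsilyloxy)-4β,8α-dihydroxy-1β,8β-dimethyl-5αH-perhydroazulen-7-one | O[C@H]1CC[C@]2(C)C[C@H](O[Si](C)(C)C(C)(C)C)[C@](C)(O)C(=O)C[C@H]21
F6 | step 15 | 4β-acetoxy-9α-(tert-butyldimethylsilyloxy)-8α-hydroxy-1β,8β-dimethyl-5αH-perhydroazulen-7-one | CC(=O)O[C@H]1CC[C@]2(C)C[C@H](O[Si](C)(C)C(C)(C)C)[C@](C)(O)C(=O)C[C@H]21
F7 | step 15 | 4β-acetoxy-7,8α,9α-tris(tert-butyldimethylsilyloxy)-1β,8β-dimethyl-5αH-hydroazul-6-ene | CC(=O)O[C@H]1CC[C@]2(C)C[C@H](O[Si](C)(C)C(C)(C)C)[C@](C)(O[Si](C)(C)C(C)(C)C)C(O[Si](C)(C)C(C)(C)C)=C[C@H]21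
F8 | step 17 | 7,8α,9α-tris(tert-butyldimethylsilyloxy)-4α-isopropenyl-1β,8β-dimethyl-5αH-hydroazul-6-en-4β-ol | C=C(C)[C@]1(O)CC[C@]2(C)C[C@H](O[Si](C)(C)C(C)(C)C)[C@](C)(O[Si](C)(C)C(C)(C)C)C(O[Si](C)(C)C(C)(C)C)=C[C@H]21
A1 | alternative 1 | 1,1-(ethylenedioxy)-3a,6-dimethyl-2,3,3a,6-tetrahydroazulen-7(1H)-one | C[C@H]1C=C[C@@]2(C)CCC3(OCCO3)C2=CC1=O
A2 | alternative 1 | 1-(2-diazoacetyl)-5-methyl-6-[(E)-prop-1-enyl]bicyclo[3.1.0]hexan-2-one ethylene ketal (propenyl cis to the diazoacetyl group) | [N-]=[N+]=CC(=O)[C@]12[C@H](/C=C/C)[C@@]1(C)CCC23OCCO3
A3 | alternative 2 | methyl 2-[2-(tert-butyldimethylsilyloxy)ethyl]-2-methyl-5-oxocyclopentane-1-carboxylate (ester trans to the silyloxyethyl chain) | COC(=O)[C@H]1C(=O)CC[C@]1(C)CCO[Si](C)(C)C(C)(C)C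
A4 | alternative 2 | methyl (6S)-8-(tert-butyldimethylsilyloxy)-2-diazo-6-methyl-3-oxooctanoate | COC(=O)C(=[N+]=[N-])C(=O)CC[C@H](C)CCO[Si](C)(C)C(C)(C)C
A5 | alternative 2 | (S)-citronellol | CC(C)=CCC[C@H](C)CCO
A6 | alternative 3 | methyl 1-(tert-butyldimethylsilyloxy)-3a-methyl-1,2,3,3a,4,7-hexahydroazulene-6-carboxylate | COC(=O)C1=CC[C@@]2(C)CC[C@H](O[Si](C)(C)C(C)(C)C)C2=CC1
A7 | alternative 3 | tert-butyldimethyl[(1S)-3-methyl-2-vinylcyclopent-2-en-1-yloxy]silane | C=CC1=C(C)CC[C@@H]1O[Si](C)(C)C(C)(C)C
A8 | alternative 3 | methyl 2-diazobut-3-enoate | COC(=O)C(=[N+]=[N-])C=C
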